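The readings were generated by integration for an exercise, and the scatter is random.

I followed the catalyst.

| setting | summer | winter | midnight |
|---|---|---|---|
| substrate | 80.0 mM | 80.0 mM | 80.0 mM |
| free catalyst | 2.40 mM | 3.60 mM | 2.40 mM |
| time |  |  | 150 h |

- summer run (time / h: [product] / mM): 5.3: 16.64; 11: 26.96; 16: 32.10; 21: 36.45; 26: 39.09; 32: 41.71; 37: 44.01
- winter run (time / h: [product] / mM): 5.3: 26.08; 11: 40.45; 16: 48.41; 21: 53.90; 26: 57.88; 32: 61.53; 37: 63.61

(readings scatter by 0.2 mM)

- Overall: substrate -> product, with free catalyst as catalyst.
- Constant volume, constant temperature.
- An order is taken over about fifteen percent of the charge, up and down.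

- apparent order in [free catalyst] of the starting rate, round the charge of the summer run (the rate where two percent of its substrate have turned into product)
- product in the midnight run at 150 h, as a share of the substrate charged

Substrate becomes product through free catalyst, so I opened a ledger on what each millimolar of catalyst bought. In the summer run the first-order constant k, which is rate over remaining substrate and so an inverse time constant, fell from 0.0312 h⁻¹ near 21.8 mM of product to 0.0116 h⁻¹ near 41.6 mM. So k fell against product at a slope b = 0.989 L mol⁻¹ h⁻¹, and I assumed the same slope for the winter run.

First entry: in the winter run k stood at 0.0544 h⁻¹ near 33.3 mM of product, and run back to zero product, k read 0.0528 h⁻¹ in the summer run and 0.0873 h⁻¹ in the winter run. Against added catalyst, k therefore rose at a slope c = 28.8 L mol⁻¹ h⁻¹. Second entry: the summer start then counted as W = 1.83 mM of working catalyst out of 2.40 mM charged. Third entry: dividing c by b gave Y = 29.1, the product made per unit of working catalyst lost, its turnover number. To close the books, the midnight run has the summer charge, so W buys 53.3 mM of product and leaves 26.7 mM of substrate unturned. The last gap closes with a time constant of 37.9 h, and 150 h is 3.96 of those, so I committed to 66.7%.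

The forecast gave an order of 1.25 and a share of 71%, higher than mine, since it read the zero of k near 55 mM and noted that “the tail flattens slightly above the line”.

The flask gave an order of 1.5 and, for the midnight run, 64.8%.

    free catalyst + substrate → product + free catalyst (30.64 L mol⁻¹ h⁻¹)
    free catalyst + impurity → spent catalyst
    free catalyst + substrate → spent catalyst + substrate (1.004 L mol⁻¹ h⁻¹)

At each meeting with substrate, free catalyst either makes product or becomes spent catalyst, and substrate stands in both steps, so Y holds however much substrate remains. Taking away the loss of free catalyst to spent catalyst at its meetings with substrate brings the midnight run to >99.9%, so that loss is why it stops short. The impurity takes 0.692 mM at once, and Y prices the remaining 1.71 mM at 62.1% of the charge, against 64.8%. With the impurity absent, Y prices the whole 2.40 mM at 87.2%, and that run gave 87.3%.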